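Z comes from E and X, and the useful question is how much of the E lost ends as Z.

| setting | Monday's | Thursday's | Saturday's | Friday's | oak | larch | elm | birch | cedar |
|---|---|---|---|---|---|---|---|---|---|
| E | 0.050 M | 0.050 M | 0.050 M | 0.10 M | 0.050 M | 0.050 M | 0.050 M | 0.050 M (fed, over 20 h) | 0.050 M |
| X | 1 equiv | 0.50 equiv | 2 equiv | 1 equiv | 1.00 equiv (fed, over 2.0 h) | 1.00 equiv (fed, over 20 h) | 1.00 equiv | 1.00 equiv | 1.00 equiv (in portions, 2, over 20 h) |
| remark | run made earlier | run made earlier | run made earlier | run made earlier | all else is in the flask from the start; the feed brings no volume worth counting | all else is in the flask from the start; the feed brings no volume worth counting | everything together at the start | all else is in the flask from the start; the feed brings no volume worth counting | first portion at the start, last at 20 h |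
| time |  |  |  |  | 25 h | 25 h | 25 h | 25 h | 25 h |

| run | time / h | Z / % | E / % |
|---|---|---|---|
| Monday's | 3.00 | 45 | 33 |
| Monday's | 6.00 | 54 | 15 |
| Monday's | 10.0 | 66 | 11 |
| Monday's | 12.0 | 67 | 9 |
| Monday's | 15.0 | 66 | 3 |
| Thursday's | 4.00 | 28 | 44 |
| Thursday's | 8.00 | 33 | 27 |
| Thursday's | 12.0 | 41 | 18 |
| Thursday's | 15.0 | 42 | 15 |
| Thursday's | 20.0 | 44 | 10 |
| Saturday's | 4.00 | 73 | 10 |
| Saturday's | 8.00 | 85 | 0 |
| Saturday's | 12.0 | 87 | 3 |
| Saturday's | 15.0 | 92 | 1 |
| Saturday's | 20.0 | 85 | 3 |
| Friday's | 2.00 | 54 | 26 |
| Friday's | 5.00 | 66 | 11 |
| Friday's | 10.0 | 72 | 2 |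
| Friday's | 15.0 | 71 | 3 |
| Friday's | 20.0 | 74 | 2 |

(each reading ± 2 percentage points)



- the flask that comes out highest in amount of Z, in percent of the E charged, or "all alike" when all lie within 1.5 percentage points (oak / larch / elm / birch / cedar / all alike)
- Z at the end, in percent of the E charged, oak
- Z at the end, in percent of the E charged, larch
- Z at the end, in percent of the E charged, elm
- Z at the end, in percent of the E charged, birch
- Z at the end, in percent of the E charged, cedar

Each Z takes one X, so in percent of the E charged, the X left is the X charged less Z. Friday's run at 5.00 h stood where Monday's stood at 10.0 h, with Z 66% and E 11%, at twice the concentration and half the time. So I took both losses of E as second order, which makes the selectivity, the share of E lost that becomes Z, equal to [X]/([X] + split × [E]).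

From the first readings of Monday's and Friday's runs, with [X]/[E] taken midway between the start and the reading, I read 0.582 for the split, the E lost aside per E turned into Z when [X] equals [E]. For elm, integrating the share until E is gone leaves X at the split to the power of one over one minus the split, so I reckoned Z with E gone at 72.6%. A feed of E begins with [X]/[E] high and a feed of X begins with it low, and the share goes with that ratio.

The forecast named birch and gave oak 66%, larch 38%, elm 70%, birch 73% and cedar 50%, with larch “X starved while E self-destructs”. Its elm, given for 25 h, lay 2.6 percentage points below my figure for E gone.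

The flasks gave oak 64.9%, larch 39.6%, elm 72.1%, birch 74.7% and cedar 50.0%, so birch came out highest.

    E + X → Z + G (k = 7.01 M⁻¹ h⁻¹)
    2 E → Q (k = 1.90 M⁻¹ h⁻¹)
    D ⇌ G, rate k3*(cs3 - [G]) while solid is left; crystals form when [G] > cs3 (solubility = 0.780 mM, k = 45.0 h⁻¹)

In birch at 25.0 h, with E 12.3% and X 25.3%, the split gives a share of 77.9% at that moment. Birch with 0.250 equiv of X has X as its limiting reagent, so the balance of X allows Z up to 25.0% of the E charged. That flask ended at 25.0 h with Z 23.1%, E 29.6% and X 7.56% of its own charge, and the split puts its share at that moment at 9.88%.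

All runs come from a simulation with made-up constants.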